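The earlier runs and the new flask are simulated for an exercise; noise was put on by code.

The amounts came first: Friday's and Saturday's runs and the new flasks, midnight and dawn, held 100 µM of X and 25 µM of J, and they differed in the D charged.

| flask | D | X | J | remark | time |
|---|---|---|---|---|---|
| Friday's | 0.011 M | 100 µM | 25 µM | run made earlier |  |
| Saturday's | 0.061 M | 100 µM | 25 µM | run made earlier |  |
| midnight | 0.020 M | 100 µM | 25 µM |  | 50 min |
| dawn | 0.080 M | 100 µM | 25 µM |  | 50 min |

| run | time / min | Z / % | D / % |
|---|---|---|---|
| Friday's | 2.50 | 1 | 98 |
| Friday's | 8.00 | 12 | 87 |
| Friday's | 15.0 | 31 | 68 |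
| Friday's | 20.0 | 45 | 56 |
| Friday's | 30.0 | 67 | 33 |
| Friday's | 40.0 | 81 | 22 |
| Friday's | 50.0 | 89 | 11 |
| Saturday's | 4.00 | 13 | 87 |
| Saturday's | 6.00 | 25 | 78 |
| Saturday's | 10.0 | 39 | 57 |
| Saturday's | 15.0 | 56 | 45 |
| Saturday's | 20.0 | 69 | 29 |
| Saturday's | 30.0 | 83 | 18 |
| Saturday's | 50.0 | 96 | 5 |

(readings scatter by 2 percentage points)

- the average divides the monomer in chains by the number of chains begun, living and dead together
- the earlier runs were read with a standard deviation of 2 percentage points
- the earlier runs do not show the number of chains; that part of a forecast is a guess

1. which of the two ends with the longer chains by the average number of monomer units in a chain (chains begun, living or dead) ("neither" if they lie within 10%) (midnight / dawn / neither)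
2. average number of monomer units in a chain (chains begun, living or dead) at the end, midnight
3. average number of monomer units in a chain (chains begun, living or dead) at the end, dawn

The average length is the Z made over the chains begun, so I took the settings in turn. [D] came first. Midnight held 200 D per X and dawn 800. This D charged per X charged, the charge ratio (the target degree of polymerisation), is the length if the charged D ends in chains and each X begins one, so by hand dawn stood ahead by a factor of 4.00.

Time came next. Saturday's D readings fell from 57% to 18% between 10.0 min and 30.0 min, which I read as a first-order constant of about 0.0576 min⁻¹, and integrating that loss over 50 min gave my estimate of 5.60% of the D remaining, though Friday's run, with less D charged, still read 11% at 50.0 min.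

[X] and [J] came last. The runs did not vary them and do not show the number of chains. By hand, at fixed [D] a larger [X] lowers the ratio, and if each J took one X, 75.0 µM of chains would stand and the length would rise by a factor of 1.33. My own reckoning for dawn, carrying Saturday's estimate over and with each X beginning a chain, was 755, and that factor was a guess on top of it.

The forecast said dawn, with 192 at midnight and 770 at dawn, reading from the runs that “initiation is slow and proportional to D”. For dawn it stood above my figure.

The flasks gave dawn: 263 at midnight and 986 at dawn, 1.32 and 1.23 times the charge ratio.

    D + X → Q + Z (k = 6.70 L mol⁻¹ min⁻¹)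
    X + J → L (k = 13000 L mol⁻¹ min⁻¹)
    D + Q → Z + Q, rate k3*[Q]*[D] (k = 880 L mol⁻¹ min⁻¹)

At the charges, the pseudo-first-order constant of X going to L was 0.325 min⁻¹, larger than that of X going into chains at midnight, 0.134 min⁻¹, and smaller than that of X going into chains at dawn, 0.536 min⁻¹. At the end midnight held Q at 7.06 × 10⁻⁵ M with J at 0.00529% of its charge, and dawn held Q at 7.83 × 10⁻⁵ M with J at 13.0%. A neighbour flask, like dawn but with 0.20 M of D, charge ratio 2000, gave 2280, which is 1.14 times that ratio, with Q at 8.56 × 10⁻⁵ M.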